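**Plan**

1. Labels used below: monocycle C1 (stereogenic CH), C2 (C=CH2), C3, C4, C5 (CH2), C6 (CMe2); chain C1–C16–C15–C14(Me)=C13–C12–C11–decalin C9 (alkene C8=C9, stereocentres C5 and C10 of the decalin).
2. Retrosynthesis: C12–C13 is cut first (sp3–sp2 Negishi coupling, the (E)-alkenyl iodide coming from an alkyne by carboalumination); then C3–C4 and C5–C6 of the monocycle are cut together in a [4+2] sense.
3. Enabling feature: C2 is a masked ketone, so C3=C2(OSi)–C1=C6Me2 is a 2-silyloxydiene and C4–C5 an acrylate. The acrylate carboxyl carbon (on C5) is tied as an ester to an oxygen on C14, three atoms along the chain from C1. The cycloaddition is therefore intramolecular (type 2) and gives a bicyclo[5.3.1] lactone whose one-carbon bridge is the gem-dimethyl carbon C6, as C15 is in the taxane A/B system.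
4. Forward: the diene–acrylate is made from mesityl oxide, (R)-but-3-en-2-ol and acryloyl chloride. The cycloaddition closes the six-membered ring and a temporary eight-membered lactone. Then follow C2=CH2, lactone opening, loss of the carboxyl carbon, and C14 carbinol → methyl ketone → C13≡C14 alkyne → (E)-C13=C14(Me) iodide. The decalin half, from (+)-sclareolide, is joined last.
5. Stereochemistry: the decalin centres come from (+)-sclareolide. C1 is fixed by the lactone bridge to C5, whose configuration is relayed from C14 of (R)-but-3-en-2-ol (both helper centres are erased later). The E alkene comes from syn-carboalumination.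

Key step: step 5

Assumption: the sense of induction from C14 is a model-based guess, not a secure prediction. The C14 methyl group is taken to sit on the outer side of the forming lactone ring (carbinol C–H in the ester plane), which for the (R)-alcohol is expected to lead to the (5S) adduct. If the sense proved opposite, the equally commercial (S)-alcohol would be used with no other change.

**Route**

Step 1
Reactants: 1 mesityl oxide (4-methylpent-3-en-2-one)
Product: 3 3-bromo-4-methylpent-3-en-2-one, via dibromide 2 (not isolated)
Conditions: Br2, CH2Cl2, 0 °C; then Et3N, 0 °C → rt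
Reagents that add atoms: bromine, BrBr
Why: Bromination–dehydrobromination of a conjugated ketone: Br2 adds to the alkene and the amine removes HBr by E1cB through the acidic C–H next to the carbonyl group, which should give the α-bromo enone.

Step 2
Reactants: 4 (R)-but-3-en-2-ol; 3 3-bromo-4-methylpent-3-en-2-one
Product: 6 (6R)-6-hydroxy-3-(propan-2-ylidene)heptan-2-one, via alkylborane 5 (not isolated)
Conditions: 9-BBN (2.2 equiv), THF, 0 °C → rt; then 3, Pd(OAc)2 (5 mol %), SPhos (10 mol %), aq. K3PO4, THF, 50 °C
Reagents that add atoms: none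
Why: Anti-Markovnikov hydroboration of the terminal alkene (one equivalent of 9-BBN is used up by the OH group) followed by B-alkyl Suzuki–Miyaura coupling with the α-bromo enone should join C16 to C1 without touching the carbinol centre C14.

Step 3
Reactants: 6 (6R)-6-hydroxy-3-(propan-2-ylidene)heptan-2-one; 7 acryloyl chloride
Product: 8 (2R)-6-oxo-5-(propan-2-ylidene)heptan-2-yl prop-2-enoate
Conditions: Et3N, DMAP (5 mol %), CH2Cl2, −20 → 0 °C
Reagents that add atoms: none
Why: DMAP-catalysed acylation of the secondary alcohol puts the dienophile (the future C4–C5 unit) on the tether, and no stereocentre is affected.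

Step 4
Reactants: 8 (2R)-6-oxo-5-(propan-2-ylidene)heptan-2-yl prop-2-enoate
Product: 9 (2R)-6-[(tert-butyldimethylsilyl)oxy]-5-(propan-2-ylidene)hept-6-en-2-yl prop-2-enoate
Conditions: TBSOTf (1.3 equiv), Et3N (2 equiv), CH2Cl2, −78 → 0 °C
Reagents that add atoms: tert-butyldimethylsilyl triflate, CC(C)(C)[Si](C)(C)OS(=O)(=O)C(F)(F)F
Why: Soft enolisation (silyl triflate activation of the ketone, amine deprotonation of the acetyl methyl group) should give the cross-conjugated 2-silyloxydiene, the standard preparation of such dienes from methyl vinyl ketones; the acrylate has no enolisable hydrogen.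

Step 5
Reactants: 9 (2R)-6-[(tert-butyldimethylsilyl)oxy]-5-(propan-2-ylidene)hept-6-en-2-yl prop-2-enoate
Product: 11 (1S,4R,7S)-4,11,11-trimethyl-3-oxabicyclo[5.3.1]undecane-2,8-dione (bridged keto lactone; in the labels of the plan 1S,5S,14R), via bridgehead silyl enol ether 10 (not isolated)
Conditions: Tf2NH (10 mol %), CH2Cl2 (0.005 M), −78 → −20 °C; then 1 M HCl, THF, 0 °C
Reagents that add atoms: none
Why: Tf2NH protodesilylates a little of 9 to give TBSNTf2, which activates the acrylate carbonyl group, and the electron-rich diene C3=C2(OSi)–C1=C6 then adds across C4=C5 in a concerted but asynchronous [4+2] process (C3–C4 leading, the limiting case being a Mukaiyama–Michael/Michael sequence) that forms C3–C4 and C5–C6 together. The closest known reactions are the acid-catalysed type 2 intramolecular Diels–Alder reactions that build the bicyclo[5.3.1] A/B core of taxanes with an isopropylidene diene terminus, and the triflimide-catalysed cycloadditions of hindered 2-silyloxydienes. The carbocycle closes as the six-membered ring of a Diels–Alder adduct; because the tether sits on the inner diene carbon C1, it closes at the same time as a bridging eight-membered lactone (type 2 mode), which leaves a bridgehead silyl enol ether C1=C2 and dictates that the acyl-bearing carbon C5, not C4, bonds to C6. C5 is set by the acrylate face that the diene reaches, which the (R)-carbinol centre C14 is expected to control by keeping its methyl group on the outer side of the forming lactone ring; C1 arises on hydrolysis of the bridgehead enol ether and can only take the configuration in which its chain and the C5 acyl group are cis, since they are the two ends of one bridge. The step needs the intramolecular path to win over intermolecular Michael oligomerisation (high dilution) and it needs facial selectivity (tether stereocentre; the other C1/C5 isomer is a diastereomer through C14 and should be removable by chromatography).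

Step 6
Reactants: 11 bridged keto lactone
Product: 12 (1S,4R,7R)-4,11,11-trimethyl-8-methylidene-3-oxabicyclo[5.3.1]undecan-2-one
Conditions: Zn, CH2Br2, TiCl4, THF/CH2Cl2, 0 °C → rt
Reagents that add atoms: dibromomethane, BrCBr
Why: Takai–Lombardo methylenation uses a non-basic gem-dimetallic CH2 reagent that converts hindered, enolisable ketones in the presence of esters, and C1 cannot epimerise because it is a bridgehead.

Step 7
Reactants: 12 methylidene lactone
Product: 13 (1S,3R)-3-[(3R)-3-hydroxybutyl]-2,2-dimethyl-4-methylidenecyclohexane-1-carboxylic acid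
Conditions: KOH, MeOH/H2O, 65 °C; then 1 M HCl to pH 4, 0 °C
Reagents that add atoms: potassium hydroxide, [K+].[OH-]
Why: Saponification opens the lactone to the carboxylate and the free C14 alcohol; the exocyclic alkene and C1 are inert to base, and epimerisation at C5 would not matter because that centre is removed in step 9.

Step 8
Reactants: 13 hydroxy acid
Product: 14 (1S,3R)-2,2-dimethyl-4-methylidene-3-(3-oxobutyl)cyclohexane-1-carboxylic acid
Conditions: Dess–Martin periodinane, CH2Cl2, rt
Reagents that add atoms: none
Why: Dess–Martin oxidation of the secondary alcohol under neutral conditions gives the methyl ketone, erases the relay centre C14 and leaves the acid and the acid-sensitive exocyclic alkene untouched.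

Step 9
Reactants: 14 keto acid
Product: 16 (S)-γ-dihydroionone, 4-[(1S)-2,2-dimethyl-6-methylidenecyclohexyl]butan-2-one, via Barton ester 15 (not isolated)
Conditions: 1-hydroxypyridine-2(1H)-thione, DCC, DMAP (cat.), CH2Cl2, dark, 0 °C → rt; then t-BuSH, hν (tungsten lamp), benzene, rt
Reagents that add atoms: none
Why: Barton reductive decarboxylation: the thiohydroxamate ester fragments under light to CO2 and the C5 radical, which takes hydrogen from the thiol, so the activating carboxyl carbon leaves without trace and C1 is not involved.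

Step 10
Reactants: 16 (S)-γ-dihydroionone
Product: 18 (2S)-2-(but-3-yn-1-yl)-1,1-dimethyl-3-methylidenecyclohexane, via enol phosphate 17 (not isolated)
Conditions: LDA (1.05 equiv), THF, −78 °C; ClP(O)(OEt)2, −78 → 0 °C; LDA (2.3 equiv), −78 °C → rt; H2O
Reagents that add atoms: none
Why: Negishi's one-pot conversion of a methyl ketone into a terminal alkyne: kinetic deprotonation at the methyl group, O-phosphorylation, then base-induced elimination of the enol phosphate to the lithium acetylide.

Step 11
Reactants: 18 terminal alkyne
Product: 20 (2S)-2-[(3E)-4-iodo-3-methylbut-3-en-1-yl]-1,1-dimethyl-3-methylidenecyclohexane, via alkenylalane 19 (not isolated)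
Conditions: AlMe3 (2 equiv), Cp2ZrCl2 (0.25 equiv), CH2Cl2, rt; then I2, THF, −30 → 0 °C
Reagents that add atoms: trimethylaluminium, C[Al](C)C; iodine, II
Why: Zirconium-catalysed syn-carboalumination (Negishi) puts methyl on the inner and aluminium on the terminal alkyne carbon, and iodinolysis with retention should give the (E)-alkenyl iodide that fixes the C13=C14 geometry; the 1,1-disubstituted alkene does not react.

Step 12
Reactants: 21 (+)-sclareolide
Product: 22 methyl 2-[(4aS,8aS)-2,5,5,8a-tetramethyl-3,4,4a,5,6,7,8,8a-octahydronaphthalen-1-yl]acetate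
Conditions: conc. H2SO4, MeOH, reflux; chromatography on AgNO3-impregnated silica
Reagents that add atoms: methanol, CO
Why: Acid opens the lactone by alkyl–oxygen cleavage at the tertiary carbon C8 (E1), the alkene isomers equilibrate towards the tetrasubstituted C8=C9 alkene and Fischer esterification traps the acid; the decalin stereocentres are untouched.

Step 13
Reactants: 22 unsaturated methyl ester
Product: 23 2-[(4aS,8aS)-2,5,5,8a-tetramethyl-3,4,4a,5,6,7,8,8a-octahydronaphthalen-1-yl]ethan-1-ol
Conditions: LiAlH4, Et2O, 0 °C
Reagents that add atoms: none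
Why: Hydride reduction of the ester gives the primary alcohol, and the tetrasubstituted alkene is inert.

Step 14
Reactants: 23 homoallylic alcohol
Product: 24 (4aS,8aS)-1-(2-iodoethyl)-2,5,5,8a-tetramethyl-3,4,4a,5,6,7,8,8a-octahydronaphthalene
Conditions: I2, PPh3, imidazole, CH2Cl2, 0 °C
Reagents that add atoms: iodine, II
Why: Appel-type iodination (Garegg–Samuelsson conditions) converts the primary alcohol into the iodide by SN2 displacement of the oxyphosphonium ion under buffered conditions.

Step 15
Reactants: 24 decalin iodide; 20 (E)-alkenyl iodide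
Product: 26 target, (4aS,8aS)-1-{(3E)-6-[(1S)-2,2-dimethyl-6-methylidenecyclohexyl]-4-methylhex-3-en-1-yl}-2,5,5,8a-tetramethyl-3,4,4a,5,6,7,8,8a-octahydronaphthalene, via alkylzinc iodide 25 (not isolated)
Conditions: Zn dust (activated), LiCl, THF, 40 °C; then 20, PdCl2(dppf) (5 mol %), THF, rt → 45 °C
Reagents that add atoms: none
Why: Zinc insertion into the primary C–I bond and Negishi sp3–sp2 cross-coupling with the alkenyl iodide should join C12 to C13 with retention of the alkene geometry, as in syntheses of polyprenoids.

**Compound list**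

1 | mesityl oxide | CC(=O)C=C(C)C | starting material
2 | 3,4-dibromo-4-methylpentan-2-one (racemic) | CC(=O)C(Br)C(C)(C)Br | intermediate
3 | 3-bromo-4-methylpent-3-en-2-one | CC(=O)C(Br)=C(C)C | intermediate
4 | (R)-but-3-en-2-ol | C[C@@H](O)C=C | starting material
5 | 9-{(3R)-3-[(9-borabicyclo[3.3.1]nonan-9-yl)oxy]butyl}-9-borabicyclo[3.3.1]nonane | C[C@@H](OB1C2CCCC1CCC2)CCB1C2CCCC1CCC2 | intermediate
6 | (6R)-6-hydroxy-3-(propan-2-ylidene)heptan-2-one | CC(=O)C(CC[C@@H](C)O)=C(C)C | intermediate
7 | acryloyl chloride | C=CC(=O)Cl | starting material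
8 | (2R)-6-oxo-5-(propan-2-ylidene)heptan-2-yl prop-2-enoate | CC(=O)C(CC[C@@H](C)OC(=O)C=C)=C(C)C | intermediate
9 | (2R)-6-[(tert-butyldimethylsilyl)oxy]-5-(propan-2-ylidene)hept-6-en-2-yl prop-2-enoate | C=C(O[Si](C)(C)C(C)(C)C)C(CC[C@@H](C)OC(=O)C=C)=C(C)C | intermediate
10 | (1S,4R)-8-[(tert-butyldimethylsilyl)oxy]-4,11,11-trimethyl-3-oxabicyclo[5.3.1]undec-7-en-2-one | CC(C)(C)[Si](C)(C)OC1=C2CC[C@@H](C)OC(=O)[C@@H](CC1)C2(C)C | intermediate
11 | (1S,4R,7S)-4,11,11-trimethyl-3-oxabicyclo[5.3.1]undecane-2,8-dione | O=C1CC[C@@H]2C(=O)O[C@H](C)CC[C@H]1C2(C)C | intermediate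
12 | (1S,4R,7R)-4,11,11-trimethyl-8-methylidene-3-oxabicyclo[5.3.1]undecan-2-one | C=C1CC[C@@H]2C(=O)O[C@H](C)CC[C@H]1C2(C)C | intermediate
13 | (1S,3R)-3-[(3R)-3-hydroxybutyl]-2,2-dimethyl-4-methylidenecyclohexane-1-carboxylic acid | C=C1CC[C@H](C(=O)O)C(C)(C)[C@@H]1CC[C@@H](C)O | intermediate
14 | (1S,3R)-2,2-dimethyl-4-methylidene-3-(3-oxobutyl)cyclohexane-1-carboxylic acid | C=C1CC[C@H](C(=O)O)C(C)(C)[C@@H]1CCC(C)=O | intermediate
15 | 2-thioxopyridin-1(2H)-yl ester of 14 (Barton ester) | C=C1CC[C@H](C(=O)On2ccccc2=S)C(C)(C)[C@@H]1CCC(C)=O | intermediate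
16 | (S)-γ-dihydroionone, 4-[(1S)-2,2-dimethyl-6-methylidenecyclohexyl]butan-2-one | C=C1CCCC(C)(C)[C@@H]1CCC(C)=O | intermediate
17 | diethyl 4-[(1S)-2,2-dimethyl-6-methylidenecyclohexyl]but-1-en-2-yl phosphate | C=C1CCCC(C)(C)[C@@H]1CCC(=C)OP(=O)(OCC)OCC | intermediate
18 | (2S)-2-(but-3-yn-1-yl)-1,1-dimethyl-3-methylidenecyclohexane | C=C1CCCC(C)(C)[C@@H]1CCC#C | intermediate
19 | {(1E)-4-[(1S)-2,2-dimethyl-6-methylidenecyclohexyl]-2-methylbut-1-en-1-yl}dimethylalumane | C=C1CCCC(C)(C)[C@@H]1CC/C(C)=C/[Al](C)C | intermediate
20 | (2S)-2-[(3E)-4-iodo-3-methylbut-3-en-1-yl]-1,1-dimethyl-3-methylidenecyclohexane | C=C1CCCC(C)(C)[C@@H]1CC/C(C)=C/I | intermediate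
21 | (+)-sclareolide | O=C1O[C@]2(C)CC[C@H]3C(C)(C)CCC[C@]3(C)[C@H]2C1 | starting material
22 | methyl 2-[(4aS,8aS)-2,5,5,8a-tetramethyl-3,4,4a,5,6,7,8,8a-octahydronaphthalen-1-yl]acetate | COC(=O)CC1=C(C)CC[C@H]2C(C)(C)CCC[C@]12C | intermediate
23 | 2-[(4aS,8aS)-2,5,5,8a-tetramethyl-3,4,4a,5,6,7,8,8a-octahydronaphthalen-1-yl]ethan-1-ol | OCCC1=C(C)CC[C@H]2C(C)(C)CCC[C@]12C | intermediate
24 | (4aS,8aS)-1-(2-iodoethyl)-2,5,5,8a-tetramethyl-3,4,4a,5,6,7,8,8a-octahydronaphthalene | ICCC1=C(C)CC[C@H]2C(C)(C)CCC[C@]12C | intermediate
25 | {2-[(4aS,8aS)-2,5,5,8a-tetramethyl-3,4,4a,5,6,7,8,8a-octahydronaphthalen-1-yl]ethyl}zinc iodide | I[Zn]CCC1=C(C)CC[C@H]2C(C)(C)CCC[C@]12C | intermediate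
26 | (4aS,8aS)-1-{(3E)-6-[(1S)-2,2-dimethyl-6-methylidenecyclohexyl]-4-methylhex-3-en-1-yl}-2,5,5,8a-tetramethyl-3,4,4a,5,6,7,8,8a-octahydronaphthalene | C=C1CCCC(C)(C)[C@@H]1CC/C(C)=C/CCC1=C(C)CC[C@H]2C(C)(C)CCC[C@]12C | target

**Step count and risks**

Total step count: 15. Longest linear sequence: 12 steps (steps 1 to 11, then step 15).

Steps most likely to fail:

1. Step 5. The cycloaddition may stall after the first C–C bond or lose to intermolecular Michael oligomerisation, because the isopropylidene terminus is hindered and the ester tether must leave its preferred conformation; the facial selectivity set by C14 may also be low or opposite to the assumed sense. Fallback, from 6 back to 11, without the tether in the ring-forming event: 6 is silylated (TBSCl, imidazole) to silyl ether F1. LDA (THF, −78 °C) deprotonates the acetyl methyl group, and the cross-conjugated lithium dienolate undergoes a Michael–Michael ring closure with methyl acrylate to give keto ester F2, formed together with its C5 epimer and as a mixture at C1. TBAF and then LiOH give seco acid F3. Yamaguchi lactonisation (2,4,6-trichlorobenzoyl chloride, Et3N, then DMAP, toluene, high dilution) closes the eight-membered lactone only from isomers with the chain and the carboxyl group cis, C1 epimerising under the basic conditions. Chromatographic separation from the C1/C5 diastereomer returns 11.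

2. Step 6. Addition to the hindered carbonyl group may be slow, or the reagent may attack the lactone. Fallback, from 11 back to 12, by Peterson olefination: Me3SiCH2Li with CeCl3 (THF, −78 °C) adds to the ketone only, giving β-hydroxysilane F4 (configuration at the new carbinol carbon without consequence), and HF·pyridine in MeCN induces elimination to 12.

3. Step 12. Equilibration may be incomplete, leaving alkene position isomers (C7=C8 and exocyclic) that are hard to separate. Fallback, from 21 back to 23, placing the alkene by a reductive transposition: the lactone enolate (LDA, THF, −78 °C) is selenenylated with PhSeCl to selenide F5. H2O2 gives, by syn-elimination of the selenoxide towards C9–H, butenolide F6 with a C9=C11 alkene. SmI2 (THF/HMPA, t-BuOH) cleaves the allylic C8–O bond, and kinetic protonation of the resulting dienolate at C11 leaves the alkene at C8=C9 in acid F7. LiAlH4 reduces F7 to 23.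

**Further compounds**

F1 | step 5 | (6R)-6-[(tert-butyldimethylsilyl)oxy]-3-(propan-2-ylidene)heptan-2-one | CC(=O)C(CC[C@@H](C)O[Si](C)(C)C(C)(C)C)=C(C)C
F2 | step 5 | methyl (1S)-3-{(3R)-3-[(tert-butyldimethylsilyl)oxy]butyl}-2,2-dimethyl-4-oxocyclohexane-1-carboxylate (C3 epimers) | COC(=O)[C@H]1CCC(=O)C(CC[C@@H](C)O[Si](C)(C)C(C)(C)C)C1(C)C
F3 | step 5 | (1S)-3-[(3R)-3-hydroxybutyl]-2,2-dimethyl-4-oxocyclohexane-1-carboxylic acid (C3 epimers) | O=C(O)[C@H]1CCC(=O)C(CC[C@@H](C)O)C1(C)C
F4 | step 6 | (1S,4R,7S)-8-hydroxy-4,11,11-trimethyl-8-[(trimethylsilyl)methyl]-3-oxabicyclo[5.3.1]undecan-2-one | C[Si](C)(C)CC1(O)CC[C@@H]2C(=O)O[C@H](C)CC[C@H]1C2(C)C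
F5 | step 12 | 11-(phenylselanyl)sclareolide (selenide on the lactone α-carbon) | O=C1O[C@]2(C)CC[C@H]3C(C)(C)CCC[C@]3(C)[C@H]2C1[Se]c1ccccc1
F6 | step 12 | 9(11)-dehydrosclareolide (butenolide) | O=C1O[C@]2(C)CC[C@H]3C(C)(C)CCC[C@]3(C)C2=C1
F7 | step 12 | 2-[(4aS,8aS)-2,5,5,8a-tetramethyl-3,4,4a,5,6,7,8,8a-octahydronaphthalen-1-yl]acetic acid | OC(=O)CC1=C(C)CC[C@H]2C(C)(C)CCC[C@]12C
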